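**Retrosynthetic overview**

1. The lactone (O1–C2) is closed last from a hydroxy ester. Just before that, one hydrogenation removes three benzyl ethers and opens a temporary 2-(3,4-dimethoxyphenyl)benzofuran ring (O7–C(Ar)=CH–C6), releasing the C6–CH2–CH2–Ar chain and the free O7–H.
2. That benzofuran comes from the key step, a one-pot Fischer-type sequence (oxime ether formation, [3,3]-sigmatropic shift, cyclisation, loss of NH3). It joins 3,4-dimethoxyacetophenone to an O7-aminooxy arene and forms the C6–CH2 bond, with the neighbouring carbon carried at the ketimine oxidation level.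
3. Enabling feature: the phenolic oxygen O7 on C7 stands directly ortho to C6–H in the benzo ring of the chromanone, so O7–C7=C6 can act as the aryloxy half of an O–N-tethered 3-oxa-4-aza-1,5-diene. C6 is also para to O1, whereas C8 lies between the two oxygen-bearing carbons.
4. The C4 stereocentre is set earlier by Rh/(R)-SEGPHOS 1,4-addition of an arylboronic acid to 7-bromocoumarin. The C7 bromide is later exchanged for the O7–N tether by Pd-catalysed C–O coupling.
5. Ring order: pyranone ring first (coumarin, then opened temporarily as O1-benzyl ether/methyl ester), furan ring in the key step (cleaved again), lactone ring re-closed last.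

Key step: step 5

Remark: chroman-2-one locants of the target (O1, C2–C4, C4a, C5–C8, C8a; O7 on C7) are used for the corresponding atoms of all intermediates. The C=N geometry of the imidate and oxime ether intermediates is inconsequential and left unspecified. (R)-SEGPHOS is assumed to give the (4R)-lactone, as for simpler 4-arylchroman-2-ones; otherwise the (S)-ligand would be used.

**Route**

Step 1
Reactants: 1 4-bromo-2-hydroxybenzaldehyde; 2 ethyl 2-(triphenyl-λ5-phosphanylidene)acetate
Product: 5 7-bromo-2H-chromen-2-one, via E-hydroxycinnamate ester 3 (not isolated), via Z-hydroxycinnamate ester 4 (not isolated)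
Conditions: PhNEt2, 210 °C
Reagents that add atoms: none
Why: Wittig olefination of the aldehyde gives the ortho-hydroxycinnamate 3, which equilibrates thermally with its Z isomer 4, and 4 lactonises with loss of ethanol to the coumarin (Wittig olefination/lactonisation); no stereocentre is formed.

Step 2
Reactants: 5 7-bromo-2H-chromen-2-one; 6 [3,4-bis(benzyloxy)phenyl]boronic acid
Product: 7 (4R)-4-[3,4-bis(benzyloxy)phenyl]-7-bromo-3,4-dihydro-2H-chromen-2-one
Conditions: Rh(acac)(C2H4)2 (3 mol%), (R)-SEGPHOS (3.3 mol%), 6 (3 equiv), dioxane/H2O (10:1), 60 °C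
Reagents that add atoms: none
Why: Rhodium-catalysed asymmetric 1,4-addition of an arylboronic acid to a coumarin (Hayashi–Miyaura reaction), in which the aryl–Rh(I) species bound to (R)-SEGPHOS inserts the C3=C4 bond on one enantioface and the rhodium enolate is protonated by water, so the ligand sets C4 as (R) while the aryl bromide is inert to Rh(I) under these neutral conditions.

Step 3
Reactants: 7 (4R)-4-[3,4-bis(benzyloxy)phenyl]-7-bromo-3,4-dihydro-2H-chromen-2-one
Product: 8 methyl (3R)-3-[2-(benzyloxy)-4-bromophenyl]-3-[3,4-bis(benzyloxy)phenyl]propanoate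
Conditions: K2CO3, BnBr, MeOH/acetone, 55 °C
Reagents that add atoms: benzyl bromide (BrCc1ccccc1); methanol (CO)
Why: Methoxide generated by K2CO3 in methanol opens the reactive aryl ester (lactone methanolysis) and the O1 phenoxide is trapped irreversibly by Williamson benzylation, which pulls the equilibrium to the open form; the stereocentre is not α to the carbonyl and is untouched.

Step 4
Reactants: 8 methyl (3R)-3-[2-(benzyloxy)-4-bromophenyl]-3-[3,4-bis(benzyloxy)phenyl]propanoate; 9 ethyl N-hydroxyethanimidate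
Product: 10 ethyl N-{3-(benzyloxy)-4-[(1R)-1-[3,4-bis(benzyloxy)phenyl]-3-methoxy-3-oxopropyl]phenoxy}ethanimidate
Conditions: [Pd(allyl)Cl]2 (1 mol%), t-BuBrettPhos (3 mol%), Cs2CO3, toluene, 65 °C
Reagents that add atoms: none
Why: Palladium-catalysed C–O cross-coupling (Buchwald–Hartwig type) of the unhindered aryl bromide with the O–H of ethyl acetohydroximate, a hydroxylamine equivalent, should install the O7–N tether, the bulky biaryl phosphine enforcing C–O reductive elimination while ester, benzyl ethers and the stereocentre are inert to Cs2CO3 in toluene.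

Step 5
Reactants: 10 ethyl N-{3-(benzyloxy)-4-[(1R)-1-[3,4-bis(benzyloxy)phenyl]-3-methoxy-3-oxopropyl]phenoxy}ethanimidate; 11 1-(3,4-dimethoxyphenyl)ethan-1-one
Product: 15 methyl (3R)-3-[6-(benzyloxy)-2-(3,4-dimethoxyphenyl)-1-benzofuran-5-yl]-3-[3,4-bis(benzyloxy)phenyl]propanoate, via aryloxyamine 12 (not isolated), via O-aryl ketoxime ether 13 (not isolated), via hydroxyaryl ketimine 14 (not isolated)
Conditions: HCl (4 M in dioxane, 3 equiv), H2O (1 equiv), dioxane, rt then 70 °C
Reagents that add atoms: none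
Why: Acid hydrolyses the imidate of 10 to the aryloxyammonium salt of 12, which condenses with ketone 11 to the O-aryl ketoxime ether 13; its N-protonated ene-hydroxylamine tautomer undergoes a charge-accelerated [3,3]-sigmatropic shift across C6=C7–O7–N–C(Ar)=CH2 that cleaves the weak N–O bond and forms the C6–CH2 bond, and tautomerisation of the dienone restores the arene as phenol–ketimine 14. The closest known reaction type is the Fischer-type benzofuran synthesis from O-aryl oxime ethers, including its one-pot variant from O-aryl acetohydroximates and ketones in HCl/dioxane. One ring is closed, the furan, by 5-exo-trig addition of the liberated O7–H to the protonated ketimine carbon of 14 followed by loss of ammonia to the aromatic 2-arylbenzofuran. No stereocentre is created, and the (R)-centre, which is neither enolisable nor ionisable here, should be carried through unchanged. Three selectivities are needed and are secured by the substrate: the ene-hydroxylamine can only form toward the methyl group because the aryl ketone has no other α-hydrogen; the shift should go to C6 and not C8 because C6 is para to the donor O1-benzyl ether and unhindered while C8 is wedged between O1Bn and O7 (the bias by which 3-alkoxyphenyl substrates give 6-alkoxy-benzofurans and -indoles); and only O7 can cyclise because O1 is benzylated.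

Step 6
Reactants: 15 methyl (3R)-3-[6-(benzyloxy)-2-(3,4-dimethoxyphenyl)-1-benzofuran-5-yl]-3-[3,4-bis(benzyloxy)phenyl]propanoate
Product: 17 (4R)-4-(3,4-dihydroxyphenyl)-6-[2-(3,4-dimethoxyphenyl)ethyl]-7-hydroxy-3,4-dihydro-2H-chromen-2-one, via hydroxy ester 16 (not isolated)
Conditions: H2 (10 bar), Pd(OH)2/C, EtOAc/AcOH, 60 °C; filter; then TsOH·H2O (cat.), toluene/THF, 70 °C
Reagents that add atoms: none
Why: Heterogeneous hydrogenation over palladium should saturate the furan C=C bond and then hydrogenolyse the resulting benzylic C–O bond together with the three benzyl ethers, releasing O7–H and the CH2–CH2 link, after which acid-catalysed transesterification (6-exo-trig lactonisation of O1–H onto the methyl ester) closes the chromanone; the C4 stereocentre bears only C–C bonds and a non-acidic hydrogen and is retained.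

**Compound list**

1 | 4-bromo-2-hydroxybenzaldehyde | O=Cc1ccc(Br)cc1O | starting material
2 | ethyl 2-(triphenyl-λ5-phosphanylidene)acetate | CCOC(=O)C=P(c1ccccc1)(c1ccccc1)c1ccccc1 | starting material
3 | ethyl (2E)-3-(4-bromo-2-hydroxyphenyl)prop-2-enoate | CCOC(=O)/C=C/c1ccc(Br)cc1O | intermediate
4 | ethyl (2Z)-3-(4-bromo-2-hydroxyphenyl)prop-2-enoate | CCOC(=O)/C=C\c1ccc(Br)cc1O | intermediate
5 | 7-bromo-2H-chromen-2-one | O=C1C=Cc2ccc(Br)cc2O1 | intermediate
6 | [3,4-bis(benzyloxy)phenyl]boronic acid | OB(O)c1ccc(OCc2ccccc2)c(OCc2ccccc2)c1 | starting material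
7 | (4R)-4-[3,4-bis(benzyloxy)phenyl]-7-bromo-3,4-dihydro-2H-chromen-2-one | Brc1ccc2c(c1)OC(=O)C[C@@H]2c1ccc(OCc2ccccc2)c(OCc2ccccc2)c1 | intermediate
8 | methyl (3R)-3-[2-(benzyloxy)-4-bromophenyl]-3-[3,4-bis(benzyloxy)phenyl]propanoate | COC(=O)C[C@@H](c1ccc(Br)cc1OCc1ccccc1)c1ccc(OCc2ccccc2)c(OCc2ccccc2)c1 | intermediate
9 | ethyl N-hydroxyethanimidate (ethyl acetohydroximate) | CCOC(C)=NO | starting material
10 | ethyl N-{3-(benzyloxy)-4-[(1R)-1-[3,4-bis(benzyloxy)phenyl]-3-methoxy-3-oxopropyl]phenoxy}ethanimidate | COC(=O)C[C@@H](c1ccc(ON=C(C)OCC)cc1OCc1ccccc1)c1ccc(OCc2ccccc2)c(OCc2ccccc2)c1 | intermediate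
11 | 1-(3,4-dimethoxyphenyl)ethan-1-one | CC(=O)c1ccc(OC)c(OC)c1 | starting material
12 | methyl (3R)-3-[4-(aminooxy)-2-(benzyloxy)phenyl]-3-[3,4-bis(benzyloxy)phenyl]propanoate | COC(=O)C[C@@H](c1ccc(ON)cc1OCc1ccccc1)c1ccc(OCc2ccccc2)c(OCc2ccccc2)c1 | intermediate
13 | methyl (3R)-3-[2-(benzyloxy)-4-({[1-(3,4-dimethoxyphenyl)ethylidene]amino}oxy)phenyl]-3-[3,4-bis(benzyloxy)phenyl]propanoate | COC(=O)C[C@@H](c1ccc(ON=C(C)c2ccc(OC)c(OC)c2)cc1OCc1ccccc1)c1ccc(OCc2ccccc2)c(OCc2ccccc2)c1 | intermediate
14 | methyl (3R)-3-{2-(benzyloxy)-5-[2-(3,4-dimethoxyphenyl)-2-iminoethyl]-4-hydroxyphenyl}-3-[3,4-bis(benzyloxy)phenyl]propanoate | COC(=O)C[C@@H](c1cc(CC(=N)c2ccc(OC)c(OC)c2)c(O)cc1OCc1ccccc1)c1ccc(OCc2ccccc2)c(OCc2ccccc2)c1 | intermediate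
15 | methyl (3R)-3-[6-(benzyloxy)-2-(3,4-dimethoxyphenyl)-1-benzofuran-5-yl]-3-[3,4-bis(benzyloxy)phenyl]propanoate | COC(=O)C[C@@H](c1cc2cc(-c3ccc(OC)c(OC)c3)oc2cc1OCc1ccccc1)c1ccc(OCc2ccccc2)c(OCc2ccccc2)c1 | intermediate
16 | methyl (3R)-3-(3,4-dihydroxyphenyl)-3-{5-[2-(3,4-dimethoxyphenyl)ethyl]-2,4-dihydroxyphenyl}propanoate | COC(=O)C[C@@H](c1cc(CCc2ccc(OC)c(OC)c2)c(O)cc1O)c1ccc(O)c(O)c1 | intermediate
17 | (4R)-4-(3,4-dihydroxyphenyl)-6-[2-(3,4-dimethoxyphenyl)ethyl]-7-hydroxy-3,4-dihydro-2H-chromen-2-one | COc1ccc(CCc2cc3c(cc2O)OC(=O)C[C@@H]3c2ccc(O)c(O)c2)cc1OC | target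

**Step count and risks**

Total step count: 6. Longest linear sequence: 6 steps (1 → 5 → 7 → 8 → 10 → 15 → 17).

Steps most likely to fail:

Step 5 (key step). The sigmatropic shift may show insufficient site selectivity between the two carbons ortho to O7, or the hot acid may erode the benzyl ethers before the shift is complete. The fallback builds the same furan ring by cross-coupling and sets out from bromide 8. Miyaura borylation (B2pin2, Pd(dppf)Cl2, KOAc, dioxane, 80 °C) should give methyl (3R)-3-[2-(benzyloxy)-4-(4,4,5,5-tetramethyl-1,3,2-dioxaborolan-2-yl)phenyl]-3-[3,4-bis(benzyloxy)phenyl]propanoate F1. Oxidation (NaBO3·4H2O, THF/H2O, rt) should give the phenol methyl (3R)-3-[2-(benzyloxy)-4-hydroxyphenyl]-3-[3,4-bis(benzyloxy)phenyl]propanoate F2. Electrophilic iodination with NIS (MeCN, 0 °C) is expected at the carbon ortho to the free hydroxyl and para to the benzyl ether, giving methyl (3R)-3-[2-(benzyloxy)-4-hydroxy-5-iodophenyl]-3-[3,4-bis(benzyloxy)phenyl]propanoate F3. Sonogashira coupling of F3 with commercial 4-ethynyl-1,2-dimethoxybenzene (C#Cc1ccc(OC)c(OC)c1; Pd(PPh3)2Cl2, CuI, Et3N, DMF, 60 °C) with in situ 5-endo-dig cyclisation of the ortho-alkynylphenol returns to benzofuran 15.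

Step 6. Hydrogenation may stall at the furan C=C bond once the benzyl ethers are gone, or over-reduce an electron-rich ring under forcing conditions. The fallback separates the two reductions and sets out from 15. Ionic hydrogenation (Et3SiH, TFA, CH2Cl2, 0 °C to rt; protonation at the furan β-carbon, hydride delivery to the aryl- and oxygen-stabilised cation) should give methyl (3R)-3-[6-(benzyloxy)-2-(3,4-dimethoxyphenyl)-2,3-dihydro-1-benzofuran-5-yl]-3-[3,4-bis(benzyloxy)phenyl]propanoate F4 as a mixture of epimers at the new, later destroyed, centre. Mild hydrogenolysis (H2 1 bar, Pd/C, EtOAc/AcOH, rt) then cleaves the benzylic C–O bond and the benzyl ethers to hydroxy ester 16, which rejoins the route at the lactonisation.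

Step 2. Protodeboronation of the electron-rich boronic acid may outrun insertion, or enantiofacial control on this coumarin may be insufficient. The fallback separates aryl transfer from stereocontrol and sets out from coumarin 5. Pd(II)-catalysed oxidative Heck arylation with 6 (Pd(OAc)2, 1,10-phenanthroline, O2, DMF, 80 °C) should give 4-[3,4-bis(benzyloxy)phenyl]-7-bromo-2H-chromen-2-one F5. CuH-catalysed asymmetric conjugate reduction (Cu(OAc)2, DTBM-SEGPHOS enantiomer chosen to deliver hydride to the face that gives (R), (EtO)2MeSiH, t-BuOH, toluene, 0 °C) then returns to lactone 7.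

**Further compounds**

F1 | step 5 | methyl (3R)-3-[2-(benzyloxy)-4-(4,4,5,5-tetramethyl-1,3,2-dioxaborolan-2-yl)phenyl]-3-[3,4-bis(benzyloxy)phenyl]propanoate | COC(=O)C[C@@H](c1ccc(B2OC(C)(C)C(C)(C)O2)cc1OCc1ccccc1)c1ccc(OCc2ccccc2)c(OCc2ccccc2)c1
F2 | step 5 | methyl (3R)-3-[2-(benzyloxy)-4-hydroxyphenyl]-3-[3,4-bis(benzyloxy)phenyl]propanoate | COC(=O)C[C@@H](c1ccc(O)cc1OCc1ccccc1)c1ccc(OCc2ccccc2)c(OCc2ccccc2)c1
F3 | step 5 | methyl (3R)-3-[2-(benzyloxy)-4-hydroxy-5-iodophenyl]-3-[3,4-bis(benzyloxy)phenyl]propanoate | COC(=O)C[C@@H](c1cc(I)c(O)cc1OCc1ccccc1)c1ccc(OCc2ccccc2)c(OCc2ccccc2)c1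
F4 | step 6 | methyl (3R)-3-[6-(benzyloxy)-2-(3,4-dimethoxyphenyl)-2,3-dihydro-1-benzofuran-5-yl]-3-[3,4-bis(benzyloxy)phenyl]propanoate (either configuration at the dihydrofuran carbon) | COC(=O)C[C@@H](c1cc2CC(c3ccc(OC)c(OC)c3)Oc2cc1OCc1ccccc1)c1ccc(OCc2ccccc2)c(OCc2ccccc2)c1
F5 | step 2 | 4-[3,4-bis(benzyloxy)phenyl]-7-bromo-2H-chromen-2-one | O=C1C=C(c2ccc(OCc3ccccc3)c(OCc3ccccc3)c2)c2ccc(Br)cc2O1
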